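## Analysis of the target

Target 19 is a 2,3-dihydrobenzofuran neolignan. Ring A (the benzo ring, C3a to C7a) is fused to the dihydrofuran ring B (O1, C2, C3). C2 carries the 3,4,5-trimethoxyphenyl ring C, C3 a hydroxymethyl group, and C5 (para to O1) an (E)-3-hydroxyprop-1-enyl chain. There are two adjacent stereocentres, C2 (R) and C3 (S), trans to each other; both are benzylic and C2 is also bound to oxygen. The sensitive groups are the cinnamyl alcohol (conjugated to O1 through ring A, so easily ionised by acid, oxidised or hydrogenated), the benzylic C2–O1 bond (acid, hydrogenolysis), and two primary alcohols that must stay distinguishable until the end. The trans relationship is the more stable one and is not the problem. The hard part is the absolute configuration of two benzylic centres that offer no handle for an auxiliary. The strategy rests on the substitution pattern of C2 and C3: C2 bears ring C and oxygen, C3 bears C3a of ring A and a CH2O carbon. This is the pattern left when an (E)-alkenylboron compound O–CH2–CH=CH–B is diarylated anti across its double bond and boron is then exchanged for oxygen. Because C5 is para to C7a, an ester at C5 serves both as the precursor of the side chain and as the activating group for closing O1–C7a by displacement of fluoride.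

## Retrosynthetic reasoning

**Side chain.** Target 19 is traced to its silyl ether 18, so that the two primary alcohols stay distinct until the last step. The allylic alcohol of 18 comes from the unsaturated ester 17. The Cα=Cβ double bond of 17 is cut by a Wittig disconnection to aldehyde 16, which is made from benzylic alcohol 15 and is not isolated. Alcohol 15 comes from the methyl ester 14. Cutting here puts a plain ester on C5 during all earlier steps, where it is robust and electron-withdrawing.

**O1–C7a.** Ring B of 14 is opened at the aryl–oxygen bond, giving the fluoro alcohol 13. This cut leaves all four bonds at C2 and C3 untouched, so the forward ring closure (alkoxide onto the fluorinated carbon para to the ester, 5-exo) cannot change either stereocentre. Cutting O1–C2 instead would place a leaving group on a benzylic carbon and risk the C2 configuration.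

**C–O from C–B.** The carbinol of 13 is traced to the boronic ester 12. The forward oxidation proceeds with retention, so the C1 configuration of 12 is carried into C2 of the ring.

**Key disconnection.** In 12 the bond from C1 to ring C and the bond from C2 to ring A are cut together. This gives three pieces: aryllithium 10 (from bromide 9), the (E)-alkenylboronic ester 6 and aryl triflate 8. In the forward direction 10 and 6 form the ate complex 11, and a palladium catalyst with a chiral ferrocenyl diphosphine joins 11 and 8. Both skeletal bonds and both stereocentres are made in this one operation. The diol on boron is the hindered cis-diol 2 rather than pinacol, because a substituent on the alkene carbon remote from boron otherwise favours plain cross-coupling. The silyl group is triisopropylsilyl rather than a smaller one, because 13 is a 1,3-diol monoether and will later be exposed to strong base.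

**Building blocks.** Boronic ester 6 is traced to alkyne 4 and diol 2 through the catechol ester 5 (hydroboration, then ligand exchange on boron). Alkyne 4 comes from propargyl alcohol 3, diol 2 from dione 1, and triflate 8 from phenol 7.

## Alternatives that were turned down

**Alternative 1:** ring contraction of a flavanone. The C3–C3a bond is traced to a 1,2-shift of the ring A carbon from C4 to C3 of the enantiopure flavanone A2, (2R)-6-bromo-2-(3,4,5-trimethoxyphenyl)chroman-4-one. In the forward step PhI(OAc)2 and H2SO4 in trimethyl orthoformate should convert A2 through its enol ether and ketal into the trans ester A1, methyl (2R,3R)-5-bromo-2-(3,4,5-trimethoxyphenyl)-2,3-dihydrobenzofuran-3-carboxylate.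
- For: it is short. A2 could come from an asymmetric conjugate arylation, and after the contraction only ester reduction and a cross-coupling at the bromide remain. On step count it is clearly stronger than the chosen route. The C3 centre is epimerisable next to the ester and should settle trans.
- Against: the absolute configuration rests on the C2 centre of A2 alone. That centre is benzylic, bound to oxygen and β to a carbonyl, so strong acid can open the ring by retro-oxa-Michael reaction to the hydroxychalcone and erode it. The oxidised intermediate also has a second migrating group available: a shift of ring C from C2 to C3 gives the isoflavone A3, 6-bromo-3-(3,4,5-trimethoxyphenyl)chromen-4-one. Ring A is deactivated by bromine, so this competition is not clearly won.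
- Comparison: the chosen route is longer, but it sets both centres by catalyst control under non-acidic conditions, and no later step can reach them.

**Alternative 2:** [2+2+2] cycloaddition. Ring A is cut into three alkyne units, forming C3a–C7a, C4–C5 and C6–C7 forward. With RhCl(PPh3)3 the diyne A5 (a silylated ynol ether on the C2 oxygen and a terminal alkyne on C3) and the enyne A6, (E)-tert-butyldimethyl(pent-2-en-4-ynyloxy)silane, should give A4, the 7-trimethylsilyl bis(silyl ether) of the target.
- For: ring A, ring B and the complete side chain appear in one step, which no other approach matches. The silyl group on the ynol ether should steer the substituted carbon of A6 away from C7.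
- Against: the cycloaddition creates no stereocentre. Both must already be in A5, an acyclic anti-configured propargylic ynol ether that needs its own asymmetric synthesis. Ynol ethers with a hydrogen β to oxygen lose ketene on warming. A6 can trimerise with itself or react through its alkene. The C7 silyl group and two silyl ethers must then be removed.
- Comparison: it is the most convergent plan for the carbon skeleton, but it moves the stereochemical problem into a fragile precursor and is longer overall. The chosen route solves that problem in the bond-forming step itself.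

**Alternative 3:** sulfonium ylide [4+1] annulation. C2–C3 and O1–C2 are cut. With Cs2CO3 a sulfonyl phenol should release the ortho-quinone methide A8, (6E)-4-bromo-6-[2-(tert-butyldimethylsilyloxy)ethylidene]cyclohexa-2,4-dien-1-one. A chiral 3,4,5-trimethoxybenzyl sulfonium ylide then adds to its methide carbon and the phenoxide displaces the sulfide, giving A7, (2R,3S)-5-bromo-3-(tert-butyldimethylsilyloxymethyl)-2-(3,4,5-trimethoxyphenyl)-2,3-dihydrobenzofuran.
- For: the ring and both stereocentres form in one convergent step, trans selectivity is inherent to the betaine pathway, and only a coupling at the bromide and a desilylation remain. It is shorter than the chosen route.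
- Against: the enantioselectivity comes from a stoichiometric chiral sulfide. A8 carries an alkyl group with hydrogens on the methide carbon, so it can tautomerise to a vinylphenol (here a conjugated silyl enol ether) before the ylide arrives. Reversible betaine formation with a semi-stabilised ylide makes the enantiomeric outcome hard to predict.
- Comparison: it wins on step count. The chosen route offers a catalytic, ligand-controlled absolute configuration and a relative configuration fixed by a stereospecific addition rather than by betaine equilibration.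

Key step: step 5

Assumption: the enantiomer of the ligand 1,1′-bis[bis(4-methoxy-3,5-dimethylphenyl)phosphino]-2,2′-bis[α-(dimethylamino)benzyl]ferrocene (Mandyphos, C64H74FeN2O4P2) that leads to the (1R,2S) product is used; its sense of induction on this substrate would have to be confirmed by correlation, and the other enantiomer is taken if it is reversed.

## Route

Step 1
Reactants: 1 acenaphthylene-1,2-dione
Product: 2 cis-1,2-dimethyl-1,2-dihydroacenaphthylene-1,2-diol (meso)
Conditions: AlMe3 (excess), toluene, 0 °C → rt; aq. HCl; recrystallisation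
Reagents that add atoms: trimethylaluminium, C[Al](C)C
Why: Double 1,2-addition of a methylaluminium reagent to the 1,2-dione; the second methyl group is expected to enter on the face away from the aluminium alkoxide of the first adduct, which places the two hydroxyl groups cis, and any trans diol should be removed by crystallisation.

Step 2
Reactants: 3 prop-2-yn-1-ol
Product: 4 triisopropyl(prop-2-yn-1-yloxy)silane
Conditions: i-Pr3SiCl, imidazole, CH2Cl2, 0 °C → rt
Reagents that add atoms: chlorotriisopropylsilane, CC(C)[Si](Cl)(C(C)C)C(C)C
Why: Standard silylation of a primary alcohol; the triisopropylsilyl group is chosen because it resists base-induced oxygen-to-oxygen migration later in the route.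

Step 3
Reactants: 4 triisopropyl(prop-2-yn-1-yloxy)silane; 2 cis-1,2-dimethyl-1,2-dihydroacenaphthylene-1,2-diol
Product: 6 8-[(E)-3-(triisopropylsilyloxy)prop-1-enyl]-6b,9a-dimethyl-6b,9a-dihydroacenaphtho[1,2-d][1,3,2]dioxaborole, via catechol boronic ester 5 (not isolated)
Conditions: catecholborane, neat, 70 °C; then 2, THF, rt
Reagents that add atoms: catecholborane, B1Oc2ccccc2O1
Why: Syn hydroboration of the terminal alkyne places boron on the terminal carbon and gives the E alkene; the labile catechol ester then exchanges with the aliphatic diol 2 (transesterification of a boronic ester).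

Step 4
Reactants: 7 methyl 4-fluoro-3-hydroxybenzoate
Product: 8 methyl 4-fluoro-3-(trifluoromethylsulfonyloxy)benzoate
Conditions: Tf2O, pyridine, CH2Cl2, 0 °C
Reagents that add atoms: trifluoromethanesulfonic anhydride, O=S(=O)(OS(=O)(=O)C(F)(F)F)C(F)(F)F
Why: Sulfonylation of a phenol; the triflate sits on the carbon that becomes C3a and the fluoride on the carbon that becomes C7a.

Step 5
Reactants: 9 5-bromo-1,2,3-trimethoxybenzene; 6 8-[(E)-3-(triisopropylsilyloxy)prop-1-enyl]-6b,9a-dimethyl-6b,9a-dihydroacenaphtho[1,2-d][1,3,2]dioxaborole; 8 methyl 4-fluoro-3-(trifluoromethylsulfonyloxy)benzoate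
Product: 12 methyl 4-fluoro-3-[(1R,2S)-1-(6b,9a-dimethyl-6b,9a-dihydroacenaphtho[1,2-d][1,3,2]dioxaborol-8-yl)-3-(triisopropylsilyloxy)-1-(3,4,5-trimethoxyphenyl)propan-2-yl]benzoate, via (3,4,5-trimethoxyphenyl)lithium 10 (not isolated), via lithium boron ate complex 11 (not isolated)
Conditions: 9, t-BuLi (2 equiv), Et2O, −78 °C; then 6, −78 °C → rt; solvent switch to THF; 8, Pd(OAc)2 (5 mol %), Mandyphos C64H74FeN2O4P2 (6 mol %), KOSO2CF3, THF, 60 °C
Reagents that add atoms: none
Why: Aryllithium 10 adds to boron of 6 to give the four-coordinate ate complex 11, which makes the boron-bound alkene carbon a migration terminus. Oxidative addition of zerovalent palladium into the C–OTf bond of 8 (C–F and the ester stay intact) gives a cationic divalent arylpalladium species that binds the alkene of 11; this triggers the 1,2-shift of the trimethoxyphenyl group from boron to C1 on the face opposite palladium while palladium bonds to C2, and C(sp3)–C(sp2) reductive elimination with retention places ring A on C2. The closest known reaction type is the palladium-catalysed enantioselective conjunctive cross-coupling of β-substituted alkenylboron ate complexes with aryl triflates. No ring is closed in this step. Both stereocentres arise in the same event: the relative configuration follows from stereospecific anti addition of the two aryl groups across the E double bond (the arrangement that becomes the 2,3-trans ring), and the absolute configuration is set by the chiral diphosphine on palladium, which selects the alkene face that is bound. The step needs the metallate shift to outrun direct transfer of an aryl or alkenyl group from boron to palladium; the hindered diol 2 on boron, whose oxygens are shielded by the methyl groups and the naphthalene unit, is there to block that transfer. Reductive elimination must also be faster than β-hydride or β-silyloxy loss toward the CH2OSi group, which the wide-bite-angle chelating ligand favours, and KOSO2CF3 precipitates the bromide left from the lithiation, which would otherwise block the cationic palladium.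

Step 6
Reactants: 12 methyl 4-fluoro-3-[(1R,2S)-1-(6b,9a-dimethyl-6b,9a-dihydroacenaphtho[1,2-d][1,3,2]dioxaborol-8-yl)-3-(triisopropylsilyloxy)-1-(3,4,5-trimethoxyphenyl)propan-2-yl]benzoate
Product: 13 methyl 4-fluoro-3-[(1R,2S)-1-hydroxy-3-(triisopropylsilyloxy)-1-(3,4,5-trimethoxyphenyl)propan-2-yl]benzoate
Conditions: NaBO3·4H2O, THF/H2O, rt
Reagents that add atoms: sodium perborate tetrahydrate, [Na+].[Na+].O[B-]1(O)OO[B-](O)(O)OO1.O.O.O.O.O.O
Why: Oxidation of a secondary boronic ester by 1,2-shift of carbon from boron to peroxide oxygen, which proceeds with retention at C1; the mildly basic perborate is chosen so that the methyl ester and the aryl fluoride should survive.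

Step 7
Reactants: 13 methyl 4-fluoro-3-[(1R,2S)-1-hydroxy-3-(triisopropylsilyloxy)-1-(3,4,5-trimethoxyphenyl)propan-2-yl]benzoate
Product: 14 methyl (2R,3S)-3-(triisopropylsilyloxymethyl)-2-(3,4,5-trimethoxyphenyl)-2,3-dihydro-1-benzofuran-5-carboxylate
Conditions: KN(SiMe3)2 (1.1 equiv), THF, 0 °C → rt
Reagents that add atoms: none
Why: Intramolecular nucleophilic aromatic substitution: the potassium alkoxide attacks the fluorinated carbon para to the ester (5-exo closure through a Meisenheimer intermediate) and forms O1–C7a; no bond at C2 or C3 is broken, so the trans ring follows directly from the configuration of 13.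

Step 8
Reactants: 14 methyl (2R,3S)-3-(triisopropylsilyloxymethyl)-2-(3,4,5-trimethoxyphenyl)-2,3-dihydro-1-benzofuran-5-carboxylate
Product: 15 [(2R,3S)-3-(triisopropylsilyloxymethyl)-2-(3,4,5-trimethoxyphenyl)-2,3-dihydro-1-benzofuran-5-yl]methanol
Conditions: i-Bu2AlH, CH2Cl2, −78 → 0 °C; aq. potassium sodium tartrate
Reagents that add atoms: none
Why: Hydride reduction of an aromatic ester to the benzylic alcohol; silyl ether, aryl ethers and both stereocentres are inert to the reagent.

Step 9
Reactants: 15 [(2R,3S)-3-(triisopropylsilyloxymethyl)-2-(3,4,5-trimethoxyphenyl)-2,3-dihydro-1-benzofuran-5-yl]methanol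
Product: 17 ethyl (E)-3-[(2R,3S)-3-(triisopropylsilyloxymethyl)-2-(3,4,5-trimethoxyphenyl)-2,3-dihydro-1-benzofuran-5-yl]prop-2-enoate, via aldehyde 16 (not isolated)
Conditions: MnO2, Ph3P=CHCO2Et, CH2Cl2, rt → 40 °C
Reagents that add atoms: ethyl (triphenylphosphoranylidene)acetate, CCOC(=O)C=P(c1ccccc1)(c1ccccc1)c1ccccc1
Why: Tandem oxidation–Wittig olefination: MnO2 oxidises the electron-rich benzylic alcohol to aldehyde 16, which is trapped at once by the stabilised ylide; stabilised ylides give the E alkene.

Step 10
Reactants: 17 ethyl (E)-3-[(2R,3S)-3-(triisopropylsilyloxymethyl)-2-(3,4,5-trimethoxyphenyl)-2,3-dihydro-1-benzofuran-5-yl]prop-2-enoate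
Product: 18 (E)-3-[(2R,3S)-3-(triisopropylsilyloxymethyl)-2-(3,4,5-trimethoxyphenyl)-2,3-dihydro-1-benzofuran-5-yl]prop-2-en-1-ol
Conditions: i-Bu2AlH, CH2Cl2, −78 °C; aq. potassium sodium tartrate
Reagents that add atoms: none
Why: 1,2-Reduction of an α,β-unsaturated ester to the allylic alcohol by an aluminium hydride at low temperature; the double bond and its geometry are retained.

Step 11
Reactants: 18 (E)-3-[(2R,3S)-3-(triisopropylsilyloxymethyl)-2-(3,4,5-trimethoxyphenyl)-2,3-dihydro-1-benzofuran-5-yl]prop-2-en-1-ol
Product: 19 (E)-3-[(2R,3S)-3-(hydroxymethyl)-2-(3,4,5-trimethoxyphenyl)-2,3-dihydro-1-benzofuran-5-yl]prop-2-en-1-ol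
Conditions: Bu4NF, THF, 0 °C → rt
Reagents that add atoms: none
Why: Fluoride cleavage of the silyl ether under neutral to mildly basic conditions, which avoids the acid that would ionise the cinnamyl alcohol or the benzylic C2–O1 bond.

## Compound list

1 | acenaphthylene-1,2-dione | O=C1C(=O)c2cccc3cccc1c23 | starting material
2 | cis-1,2-dimethyl-1,2-dihydroacenaphthylene-1,2-diol (meso, 1R,2S) | C[C@]1(O)[C@@](C)(O)c2cccc3cccc1c23 | intermediate
3 | prop-2-yn-1-ol | C#CCO | starting material
4 | triisopropyl(prop-2-yn-1-yloxy)silane | C#CCO[Si](C(C)C)(C(C)C)C(C)C | intermediate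
5 | 2-[(E)-3-(triisopropylsilyloxy)prop-1-enyl]-1,3,2-benzodioxaborole | CC(C)[Si](OC/C=C/B1Oc2ccccc2O1)(C(C)C)C(C)C | intermediate (not isolated)
6 | 8-[(E)-3-(triisopropylsilyloxy)prop-1-enyl]-6b,9a-dimethyl-6b,9a-dihydroacenaphtho[1,2-d][1,3,2]dioxaborole (cis ring fusion) | CC(C)[Si](OC/C=C/B1O[C@]2(C)c3cccc4cccc(c34)[C@]2(C)O1)(C(C)C)C(C)C | intermediate
7 | methyl 4-fluoro-3-hydroxybenzoate | COC(=O)c1ccc(F)c(O)c1 | starting material
8 | methyl 4-fluoro-3-(trifluoromethylsulfonyloxy)benzoate | COC(=O)c1ccc(F)c(OS(=O)(=O)C(F)(F)F)c1 | intermediate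
9 | 5-bromo-1,2,3-trimethoxybenzene | COc1cc(Br)cc(OC)c1OC | starting material
10 | (3,4,5-trimethoxyphenyl)lithium | [Li]c1cc(OC)c(OC)c(OC)c1 | intermediate (not isolated)
11 | lithium ate complex of 6 with the 3,4,5-trimethoxyphenyl group on boron (configuration at boron not defined) | [Li+].COc1cc([B-]2(/C=C/CO[Si](C(C)C)(C(C)C)C(C)C)O[C@]3(C)c4cccc5cccc(c45)[C@]3(C)O2)cc(OC)c1OC | intermediate (not isolated)
12 | methyl 4-fluoro-3-[(1R,2S)-1-(6b,9a-dimethyl-6b,9a-dihydroacenaphtho[1,2-d][1,3,2]dioxaborol-8-yl)-3-(triisopropylsilyloxy)-1-(3,4,5-trimethoxyphenyl)propan-2-yl]benzoate | COc1cc([C@@H]([C@H](CO[Si](C(C)C)(C(C)C)C(C)C)c2cc(C(=O)OC)ccc2F)B2O[C@]3(C)c4cccc5cccc(c45)[C@]3(C)O2)cc(OC)c1OC | intermediate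
13 | methyl 4-fluoro-3-[(1R,2S)-1-hydroxy-3-(triisopropylsilyloxy)-1-(3,4,5-trimethoxyphenyl)propan-2-yl]benzoate | COc1cc([C@H](O)[C@H](CO[Si](C(C)C)(C(C)C)C(C)C)c2cc(C(=O)OC)ccc2F)cc(OC)c1OC | intermediate
14 | methyl (2R,3S)-3-(triisopropylsilyloxymethyl)-2-(3,4,5-trimethoxyphenyl)-2,3-dihydro-1-benzofuran-5-carboxylate | COc1cc([C@@H]2Oc3ccc(C(=O)OC)cc3[C@H]2CO[Si](C(C)C)(C(C)C)C(C)C)cc(OC)c1OC | intermediate
15 | [(2R,3S)-3-(triisopropylsilyloxymethyl)-2-(3,4,5-trimethoxyphenyl)-2,3-dihydro-1-benzofuran-5-yl]methanol | COc1cc([C@@H]2Oc3ccc(CO)cc3[C@H]2CO[Si](C(C)C)(C(C)C)C(C)C)cc(OC)c1OC | intermediate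
16 | (2R,3S)-3-(triisopropylsilyloxymethyl)-2-(3,4,5-trimethoxyphenyl)-2,3-dihydro-1-benzofuran-5-carbaldehyde | COc1cc([C@@H]2Oc3ccc(C=O)cc3[C@H]2CO[Si](C(C)C)(C(C)C)C(C)C)cc(OC)c1OC | intermediate (not isolated)
17 | ethyl (E)-3-[(2R,3S)-3-(triisopropylsilyloxymethyl)-2-(3,4,5-trimethoxyphenyl)-2,3-dihydro-1-benzofuran-5-yl]prop-2-enoate | COc1cc([C@@H]2Oc3ccc(/C=C/C(=O)OCC)cc3[C@H]2CO[Si](C(C)C)(C(C)C)C(C)C)cc(OC)c1OC | intermediate
18 | (E)-3-[(2R,3S)-3-(triisopropylsilyloxymethyl)-2-(3,4,5-trimethoxyphenyl)-2,3-dihydro-1-benzofuran-5-yl]prop-2-en-1-ol | COc1cc([C@@H]2Oc3ccc(/C=C/CO)cc3[C@H]2CO[Si](C(C)C)(C(C)C)C(C)C)cc(OC)c1OC | intermediate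
19 | (E)-3-[(2R,3S)-3-(hydroxymethyl)-2-(3,4,5-trimethoxyphenyl)-2,3-dihydro-1-benzofuran-5-yl]prop-2-en-1-ol | COc1cc([C@@H]2Oc3ccc(/C=C/CO)cc3[C@H]2CO)cc(OC)c1OC | target

## Step count and risk

Total: 11 steps. Longest linear sequence: 9 steps (3 → 4 → 6 → 12 → 13 → 14 → 15 → 17 → 18 → 19, steps 2, 3, 5–11). Steps 1 and 4 are single-step side branches.

Least certain steps:

**Step 5 (key step).**
- What may go wrong: direct transfer of the aryl or alkenyl group from boron to palladium (plain cross-coupling) may outpace the metallate shift. The alkylpalladium intermediate may lose β-hydride or β-silyloxy toward the CH2OSi group. The allylic silyloxy substituent may lower face selectivity. Residual bromide may slow the catalyst.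
- Fallback (known auxiliary chemistry, sets out from 8, returns at 13): triflate 8 is coupled with BrZnCH2CO2t-Bu under Pd[P(t-Bu)3]2 catalysis to give the tert-butyl arylacetate F1. CF3CO2H cleaves the ester to the arylacetic acid F2. Activation with pivaloyl chloride/Et3N and the lithium salt of (4R)-4-benzyl-1,3-oxazolidin-2-one gives the N-acyl oxazolidinone F3. Its boron enolate (Bu2BOTf, i-Pr2NEt, CH2Cl2, −78 °C) reacts with 3,4,5-trimethoxybenzaldehyde in an Evans syn-aldol reaction to give the syn aldol adduct F4. NaBH4 in THF/H2O removes the auxiliary reductively, leaving the methyl benzoate, to give the diol F5. Selective silylation of the primary alcohol (i-Pr3SiCl, imidazole) gives 13.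

**Step 7.**
- What may go wrong: the alkoxide may pull the silyl group over from the neighbouring primary oxygen before it attacks the ring, after which the primary alkoxide closes a regioisomeric five-membered ring. If the displacement is slow and needs heat, base-induced opening of the new ring by elimination across C2–C3 becomes possible.
- Fallback (removes the migrating group, sets out from 13, returns at 14): Bu4NF desilylates 13 to the diol F5. Trityl chloride in pyridine protects the primary alcohol only, giving the trityl ether F6. KN(SiMe3)2 in THF closes the ring to the trityl-protected dihydrobenzofuran F7. Catalytic p-toluenesulfonic acid in MeOH/CH2Cl2 removes the trityl group to give the hydroxy ester F8. i-Pr3SiCl/imidazole then gives 14.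

**Step 6.**
- What may go wrong: oxidation of the hindered benzylic boronic ester may be slow under perborate, and stronger alkaline peroxide may saponify the methyl ester.
- Fallback (accepts the saponification, sets out from 12, returns at 13): 12 is oxidised with H2O2 and aqueous NaOH until both the C–B bond and the ester have reacted, giving the hydroxy acid F9. Me3SiCHN2 in MeOH/toluene re-forms the methyl ester selectively and gives 13.

**Step 3.**
- What may go wrong: hydroboration may give some internal boron regioisomer, or ligand exchange with the hindered diol may stop short or be accompanied by protodeboronation.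
- Fallback (goes through the free boronic acid, sets out from 4, returns at 6): alkyne 4 is hydroborated with pinacolborane under (C5H5)2Zr(H)Cl catalysis to give the pinacol ester F10. NaIO4/NH4OAc in acetone/H2O cleaves the pinacol to give the boronic acid F11. Condensation with diol 2 over MgSO4 in CH2Cl2 gives 6.

## Further compounds

F1 | step 5 | tert-butyl 2-[2-fluoro-5-(methoxycarbonyl)phenyl]acetate | COC(=O)c1ccc(F)c(CC(=O)OC(C)(C)C)c1
F2 | step 5 | 2-[2-fluoro-5-(methoxycarbonyl)phenyl]acetic acid | COC(=O)c1ccc(F)c(CC(=O)O)c1
F3 | step 5 | methyl 3-{2-[(4R)-4-benzyl-2-oxo-1,3-oxazolidin-3-yl]-2-oxoethyl}-4-fluorobenzoate | COC(=O)c1ccc(F)c(CC(=O)N2[C@H](Cc3ccccc3)COC2=O)c1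
F4 | step 5 | methyl 3-[(2R,3R)-1-[(4R)-4-benzyl-2-oxo-1,3-oxazolidin-3-yl]-3-hydroxy-1-oxo-3-(3,4,5-trimethoxyphenyl)propan-2-yl]-4-fluorobenzoate | COc1cc([C@H](O)[C@H](C(=O)N2[C@H](Cc3ccccc3)COC2=O)c2cc(C(=O)OC)ccc2F)cc(OC)c1OC
F5 | step 5 | methyl 3-[(1R,2S)-1,3-dihydroxy-1-(3,4,5-trimethoxyphenyl)propan-2-yl]-4-fluorobenzoate | COc1cc([C@H](O)[C@H](CO)c2cc(C(=O)OC)ccc2F)cc(OC)c1OC
F6 | step 7 | methyl 4-fluoro-3-[(1R,2S)-1-hydroxy-1-(3,4,5-trimethoxyphenyl)-3-(triphenylmethoxy)propan-2-yl]benzoate | COc1cc([C@H](O)[C@H](COC(c2ccccc2)(c2ccccc2)c2ccccc2)c2cc(C(=O)OC)ccc2F)cc(OC)c1OC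
F7 | step 7 | methyl (2R,3S)-2-(3,4,5-trimethoxyphenyl)-3-(triphenylmethoxymethyl)-2,3-dihydro-1-benzofuran-5-carboxylate | COc1cc([C@@H]2Oc3ccc(C(=O)OC)cc3[C@H]2COC(c2ccccc2)(c2ccccc2)c2ccccc2)cc(OC)c1OC
F8 | step 7 | methyl (2R,3S)-3-(hydroxymethyl)-2-(3,4,5-trimethoxyphenyl)-2,3-dihydro-1-benzofuran-5-carboxylate | COc1cc([C@@H]2Oc3ccc(C(=O)OC)cc3[C@H]2CO)cc(OC)c1OC
F9 | step 6 | 4-fluoro-3-[(1R,2S)-1-hydroxy-3-(triisopropylsilyloxy)-1-(3,4,5-trimethoxyphenyl)propan-2-yl]benzoic acid | COc1cc([C@H](O)[C@H](CO[Si](C(C)C)(C(C)C)C(C)C)c2cc(C(=O)O)ccc2F)cc(OC)c1OC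
F10 | step 3 | 4,4,5,5-tetramethyl-2-[(E)-3-(triisopropylsilyloxy)prop-1-enyl]-1,3,2-dioxaborolane | CC(C)[Si](OC/C=C/B1OC(C)(C)C(C)(C)O1)(C(C)C)C(C)C
F11 | step 3 | [(E)-3-(triisopropylsilyloxy)prop-1-enyl]boronic acid | CC(C)[Si](OC/C=C/B(O)O)(C(C)C)C(C)C
A1 | alternative 1 | methyl (2R,3R)-5-bromo-2-(3,4,5-trimethoxyphenyl)-2,3-dihydro-1-benzofuran-3-carboxylate | COc1cc([C@@H]2Oc3ccc(Br)cc3[C@H]2C(=O)OC)cc(OC)c1OC
A2 | alternative 1 | (2R)-6-bromo-2-(3,4,5-trimethoxyphenyl)chroman-4-one | COc1cc([C@H]2CC(=O)c3cc(Br)ccc3O2)cc(OC)c1OC
A3 | alternative 1 | 6-bromo-3-(3,4,5-trimethoxyphenyl)-4H-chromen-4-one | COc1cc(-c2coc3ccc(Br)cc3c2=O)cc(OC)c1OC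
A4 | alternative 2 | tert-butyl{[(2R,3S)-5-[(E)-3-(tert-butyldimethylsilyloxy)prop-1-enyl]-2-(3,4,5-trimethoxyphenyl)-7-(trimethylsilyl)-2,3-dihydro-1-benzofuran-3-yl]methoxy}dimethylsilane | COc1cc([C@@H]2Oc3c([Si](C)(C)C)cc(/C=C/CO[Si](C)(C)C(C)(C)C)cc3[C@H]2CO[Si](C)(C)C(C)(C)C)cc(OC)c1OC
A5 | alternative 2 | (1R,2S)-2-(tert-butyldimethylsilyloxymethyl)-1-(3,4,5-trimethoxyphenyl)but-3-yn-1-yl 2-(trimethylsilyl)ethynyl ether | COc1cc([C@@H]([C@H](CO[Si](C)(C)C(C)(C)C)C#C)OC#C[Si](C)(C)C)cc(OC)c1OC
A6 | alternative 2 | (E)-tert-butyldimethyl(pent-2-en-4-yn-1-yloxy)silane | C#C/C=C/CO[Si](C)(C)C(C)(C)C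
A7 | alternative 3 | (2R,3S)-5-bromo-3-(tert-butyldimethylsilyloxymethyl)-2-(3,4,5-trimethoxyphenyl)-2,3-dihydro-1-benzofuran | COc1cc([C@@H]2Oc3ccc(Br)cc3[C@H]2CO[Si](C)(C)C(C)(C)C)cc(OC)c1OC
A8 | alternative 3 | (6E)-4-bromo-6-[2-(tert-butyldimethylsilyloxy)ethylidene]cyclohexa-2,4-dien-1-one | O=C1C=CC(Br)=C/C1=C\CO[Si](C)(C)C(C)(C)C
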